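**Retrosynthetic overview**
1. Erypoegin F ⇐ its 2',4'-bis-MOM ether (acid deprotection last) ⇐ 2-arylbenzofuran, by Vilsmeier–Haack disconnection of the C3–CHO.
2. C2–aryl bond ⇐ Suzuki–Miyaura coupling of a 2-bromo-6-methoxy-7-prenylbenzofuran with 2,4-bis(methoxymethoxy)phenylboronic acid (two steps from 4-bromoresorcinol).
3. Furan O1–C2 bond ⇐ Cu-catalysed closure of a 2-(2,2-dibromovinyl)phenol, made by Ramirez olefination of 2-hydroxy-4-methoxy-3-prenylbenzaldehyde.
4. That salicylaldehyde ⇐ 2,4-dihydroxybenzaldehyde by C3-prenylation, then selective 4-O-methylation.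
5. Ring order: both benzene rings are bought; the furan ring is the only ring formed (step 6).

Assumption: the target has no stereocentre and no stereogenic double bond, so it is achiral and "single enantiomer" calls for no stereocontrol.

**Route**

Step 1
Reactants: 1 2,4-dihydroxybenzaldehyde; 2 prenyl bromide (1-bromo-3-methylbut-2-ene)
Product: 3 2,4-dihydroxy-3-(3-methylbut-2-en-1-yl)benzaldehyde
Conditions: KOH (1.1 equiv), H2O, 0 °C → rt, 16 h; 1 M HCl to pH 4; SiO2 (removes C5- and O-prenyl isomers)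
Reagents that add atoms: prenyl bromide 2, CC(C)=CCBr
Why: Phenoxide C-alkylation (SN2 prenylation) in water, where the solvated oxygens are shielded and C3, ortho to both oxygens, attacks the primary carbon of prenyl bromide; this is the usual, modest-yielding way to 3-prenyl-2,4-dihydroxyaryl carbonyls and forms no stereocentre.

Step 2
Reactants: 3 2,4-dihydroxy-3-(3-methylbut-2-en-1-yl)benzaldehyde; 4 iodomethane
Product: 5 2-hydroxy-4-methoxy-3-(3-methylbut-2-en-1-yl)benzaldehyde
Conditions: MeI (1.1 equiv), K2CO3 (1.1 equiv), acetone, rt, 12 h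
Reagents that add atoms: iodomethane 4, CI
Why: Williamson ether synthesis that is selective because the 2-OH is locked in a hydrogen bond to the aldehyde and is far less acidic and nucleophilic than the 4-OH.

Step 3
Reactants: 5 2-hydroxy-4-methoxy-3-(3-methylbut-2-en-1-yl)benzaldehyde; 6 carbon tetrabromide
Product: 7 6-(2,2-dibromoethenyl)-3-methoxy-2-(3-methylbut-2-en-1-yl)phenol
Conditions: CBr4 (2 equiv), PPh3 (4 equiv), CH2Cl2, 0 °C → rt, 2 h
Reagents that add atoms: carbon tetrabromide 6, BrC(Br)(Br)Br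
Why: Ramirez gem-dibromoolefination, a Wittig reaction of the ylide Ph3P=CBr2 made in the flask, which tolerates free ortho-phenols and isolated trisubstituted alkenes.

Step 4
Reactants: 8 4-bromoresorcinol (4-bromobenzene-1,3-diol); 9 chloromethyl methyl ether (MOMCl)
Product: 10 1-bromo-2,4-bis(methoxymethoxy)benzene
Conditions: MOMCl (2.5 equiv), i-Pr2NEt (3 equiv), CH2Cl2, 0 °C → rt, 6 h
Reagents that add atoms: chloromethyl methyl ether 9, COCCl
Why: Standard MOM protection, O-alkylation of both phenols by the highly reactive α-chloro ether with a hindered amine base.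

Step 5
Reactants: 10 1-bromo-2,4-bis(methoxymethoxy)benzene; 11 triisopropyl borate; 12 water
Product: 15 [2,4-bis(methoxymethoxy)phenyl]boronic acid, via aryllithium 13 (not isolated), via lithium aryltriisopropoxyborate 14 (not isolated)
Conditions: n-BuLi (1.1 equiv), THF, −78 °C, 30 min; B(Oi-Pr)3 (1.5 equiv), −78 °C → rt; 1 M HCl to pH 5, 0 °C
Reagents that add atoms: triisopropyl borate 11, CC(C)OB(OC(C)C)OC(C)C; water 12, O
Why: Lithiation–borylation in which bromine–lithium exchange outruns any ortho-deprotonation at −78 °C and gives an aryllithium chelated by the ortho MOM oxygen, which is trapped by the borate and hydrolysed under acid too mild to cleave MOM.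

Step 6
Reactants: 7 6-(2,2-dibromoethenyl)-3-methoxy-2-(3-methylbut-2-en-1-yl)phenol; 15 [2,4-bis(methoxymethoxy)phenyl]boronic acid
Product: 17 2-[2,4-bis(methoxymethoxy)phenyl]-6-methoxy-7-(3-methylbut-2-en-1-yl)-1-benzofuran, via 2-bromo-6-methoxy-7-prenylbenzofuran 16 (not isolated)
Conditions: CuI (5 mol %), K3PO4 (3.5 equiv), THF, 80 °C, 6 h; then 15 (1.3 equiv), Pd(OAc)2 (3 mol %), SPhos (6 mol %), degassed H2O, 70 °C, 4 h
Reagents that add atoms: [2,4-bis(methoxymethoxy)phenyl]boronic acid 15, OB(O)c1ccc(OCOC)cc1OCOC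
Why: One-pot copper-catalysed intramolecular Ullmann-type O-vinylation of the phenoxide onto the cis bromide closes the furan ring as a 2-bromobenzofuran, whose remaining C–Br bond then undergoes Suzuki–Miyaura coupling under conditions to which MOM ethers and the prenyl group are inert.

Step 7
Reactants: 17 2-[2,4-bis(methoxymethoxy)phenyl]-6-methoxy-7-(3-methylbut-2-en-1-yl)-1-benzofuran; 18 N,N-dimethylformamide; 12 water
Product: 20 2-[2,4-bis(methoxymethoxy)phenyl]-6-methoxy-7-(3-methylbut-2-en-1-yl)-1-benzofuran-3-carbaldehyde, via C3-iminium chloride 19 (not isolated)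
Conditions: POCl3 (1.5 equiv), DMF, 0 °C → rt, 3 h; then aq. NaOAc, rt, 1 h
Reagents that add atoms: N,N-dimethylformamide 18, CN(C)C=O; water 12, O
Why: Vilsmeier–Haack formylation at C3, the β-carbon of the aryl enol ether, where attack gives a cation stabilised by the ring oxygen and by the 2,4-dialkoxyphenyl group, so it should proceed at 0–25 °C, where the other arene positions and the prenyl alkene react much more slowly.

Step 8
Reactants: 20 2-[2,4-bis(methoxymethoxy)phenyl]-6-methoxy-7-(3-methylbut-2-en-1-yl)-1-benzofuran-3-carbaldehyde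
Product: 21 erypoegin F, 2-(2,4-dihydroxyphenyl)-6-methoxy-7-(3-methylbut-2-en-1-yl)-1-benzofuran-3-carbaldehyde
Conditions: HCl (2 M in MeOH), 45 °C, 1–2 h; then H2O/THF, rt, 30 min (returns any acetal to the aldehyde); aq. NaHCO3
Reagents that add atoms: none
Why: Acid-catalysed acetal methanolysis removes both MOM groups while the aryl methyl ether is inert and the prenyl group, which has no free ortho-hydroxyl to cyclise onto, survives the mild acid.

**Compound list**
1 | 2,4-dihydroxybenzaldehyde | O=Cc1ccc(O)cc1O | starting material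
2 | prenyl bromide (1-bromo-3-methylbut-2-ene) | CC(C)=CCBr | starting material
3 | 2,4-dihydroxy-3-(3-methylbut-2-en-1-yl)benzaldehyde | O=Cc1ccc(O)c(CC=C(C)C)c1O | intermediate
4 | iodomethane | CI | starting material
5 | 2-hydroxy-4-methoxy-3-(3-methylbut-2-en-1-yl)benzaldehyde | COc1ccc(C=O)c(O)c1CC=C(C)C | intermediate
6 | carbon tetrabromide | BrC(Br)(Br)Br | starting material
7 | 6-(2,2-dibromoethenyl)-3-methoxy-2-(3-methylbut-2-en-1-yl)phenol | COc1ccc(C=C(Br)Br)c(O)c1CC=C(C)C | intermediate
8 | 4-bromoresorcinol (4-bromobenzene-1,3-diol) | Oc1ccc(Br)c(O)c1 | starting material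
9 | chloromethyl methyl ether (MOMCl) | COCCl | starting material
10 | 1-bromo-2,4-bis(methoxymethoxy)benzene | COCOc1ccc(Br)c(OCOC)c1 | intermediate
11 | triisopropyl borate | CC(C)OB(OC(C)C)OC(C)C | starting material
12 | water | O | starting material
13 | [2,4-bis(methoxymethoxy)phenyl]lithium | [Li]c1ccc(OCOC)cc1OCOC | intermediate (not isolated)
14 | lithium [2,4-bis(methoxymethoxy)phenyl]tri(propan-2-yloxy)borate | [Li+].CC(C)O[B-](OC(C)C)(OC(C)C)c1ccc(OCOC)cc1OCOC | intermediate (not isolated)
15 | [2,4-bis(methoxymethoxy)phenyl]boronic acid | OB(O)c1ccc(OCOC)cc1OCOC | intermediate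
16 | 2-bromo-6-methoxy-7-(3-methylbut-2-en-1-yl)-1-benzofuran | COc1ccc2cc(Br)oc2c1CC=C(C)C | intermediate (not isolated)
17 | 2-[2,4-bis(methoxymethoxy)phenyl]-6-methoxy-7-(3-methylbut-2-en-1-yl)-1-benzofuran | COCOc1ccc(-c2cc3ccc(OC)c(CC=C(C)C)c3o2)c(OCOC)c1 | intermediate
18 | N,N-dimethylformamide | CN(C)C=O | starting material
19 | {2-[2,4-bis(methoxymethoxy)phenyl]-6-methoxy-7-(3-methylbut-2-en-1-yl)-1-benzofuran-3-yl}methylidene(dimethyl)ammonium chloride | C[N+](C)=Cc1c(-c2ccc(OCOC)cc2OCOC)oc2c(CC=C(C)C)c(OC)ccc12.[Cl-] | intermediate (not isolated)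
20 | 2-[2,4-bis(methoxymethoxy)phenyl]-6-methoxy-7-(3-methylbut-2-en-1-yl)-1-benzofuran-3-carbaldehyde | COCOc1ccc(-c2oc3c(CC=C(C)C)c(OC)ccc3c2C=O)c(OCOC)c1 | intermediate
21 | erypoegin F | COc1ccc2c(C=O)c(-c3ccc(O)cc3O)oc2c1CC=C(C)C | target

**Totals and risks**

Total step count: 8. Longest linear sequence: 6 (steps 1, 2, 3, 6, 7, 8); steps 4 and 5 make the boronic acid in a side branch.

Most likely to fail, first: step 1. C- versus O-alkylation and C3 versus C5 attack compete, so the yield is typically only 20–40 %. The fallback is a directed ortho-metalation route that sets out from prenyl bromide 2 and comes back to the route at 5. Commercial 3-methoxyphenol (COc1cccc(O)c1) is protected with 9 and i-Pr2NEt to give 1-methoxy-3-(methoxymethoxy)benzene F1. n-BuLi in THF at 0 °C lithiates F1 only at the carbon between the two oxygens, and CuI-mediated alkylation with 2 gives 1-methoxy-3-(methoxymethoxy)-2-(3-methylbut-2-en-1-yl)benzene F2. Brief treatment with dilute methanolic HCl at rt frees 3-methoxy-2-(3-methylbut-2-en-1-yl)phenol F3. Magnesium-mediated ortho-formylation (MgCl2, Et3N, paraformaldehyde, MeCN, reflux) at the only free ortho position of F3 then delivers 5 without any regiochemical ambiguity.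

Second: step 7. The formyl group could also enter the dialkoxyphenyl ring or C5 of the benzofuran, and POCl3/HCl could partly cleave the MOM groups or add to the prenyl alkene. Partial MOM loss alone is tolerable, since step 8 removes the MOM groups anyway. The fallback puts the C3 carbon in during ring formation, so its position is fixed; it sets out from 5 and 10 and comes back to the route at 20. Aldehyde 5 is homologated with the Ohira–Bestmann reagent (CC(=O)C(=[N+]=[N-])P(=O)(OC)OC, K2CO3, MeOH) to 6-ethynyl-3-methoxy-2-(3-methylbut-2-en-1-yl)phenol F4. Aryllithium 13, made from 10 as in step 5, is quenched with iodine to give 1-iodo-2,4-bis(methoxymethoxy)benzene F6. Sonogashira coupling of F4 with F6 at rt (PdCl2(PPh3)2, CuI, Et3N, THF) gives 6-{[2,4-bis(methoxymethoxy)phenyl]ethynyl}-3-methoxy-2-(3-methylbut-2-en-1-yl)phenol F5, isolated uncyclised. Palladium-catalysed carbonylative annulation (PdI2/thiourea, CBr4, Cs2CO3, CO 1 atm, MeOH, 40 °C) closes the furan and gives methyl 2-[2,4-bis(methoxymethoxy)phenyl]-6-methoxy-7-(3-methylbut-2-en-1-yl)-1-benzofuran-3-carboxylate F7. DIBAL-H (CH2Cl2, −78 °C) reduces F7 to {2-[2,4-bis(methoxymethoxy)phenyl]-6-methoxy-7-(3-methylbut-2-en-1-yl)-1-benzofuran-3-yl}methanol F8, and MnO2 (CH2Cl2, rt) oxidises F8 to 20.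

Third: step 3. The acidic, chelated phenol can quench the ylide, and the electron-rich aldehyde is a sluggish Wittig partner. The fallback drops the dibromoalkene and the 2-bromobenzofuran and uses an alkyne route; it sets out from 5 and comes back to the route at 17. Seyferth–Gilbert homologation of 5 with the Ohira–Bestmann reagent (K2CO3, MeOH, rt) gives 6-ethynyl-3-methoxy-2-(3-methylbut-2-en-1-yl)phenol F4. Copper-free Sonogashira coupling of F4 with bromide 10 (PdCl2(MeCN)2, XPhos, Cs2CO3, MeCN, 80 °C) forms 6-{[2,4-bis(methoxymethoxy)phenyl]ethynyl}-3-methoxy-2-(3-methylbut-2-en-1-yl)phenol F5 in the flask. Under the same basic, hot conditions F5 cycloisomerises (5-endo-dig) to 17, and this route no longer needs boronic acid 15.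

**Further compounds**
F1 | step 1 | 1-methoxy-3-(methoxymethoxy)benzene | COCOc1cccc(OC)c1
F2 | step 1 | 1-methoxy-3-(methoxymethoxy)-2-(3-methylbut-2-en-1-yl)benzene | COCOc1cccc(OC)c1CC=C(C)C
F3 | step 1 | 3-methoxy-2-(3-methylbut-2-en-1-yl)phenol | COc1cccc(O)c1CC=C(C)C
F4 | step 3 | 6-ethynyl-3-methoxy-2-(3-methylbut-2-en-1-yl)phenol | C#Cc1ccc(OC)c(CC=C(C)C)c1O
F5 | step 3 | 6-{[2,4-bis(methoxymethoxy)phenyl]ethynyl}-3-methoxy-2-(3-methylbut-2-en-1-yl)phenol | COCOc1ccc(C#Cc2ccc(OC)c(CC=C(C)C)c2O)c(OCOC)c1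
F6 | step 7 | 1-iodo-2,4-bis(methoxymethoxy)benzene | COCOc1ccc(I)c(OCOC)c1
F7 | step 7 | methyl 2-[2,4-bis(methoxymethoxy)phenyl]-6-methoxy-7-(3-methylbut-2-en-1-yl)-1-benzofuran-3-carboxylate | COCOc1ccc(-c2oc3c(CC=C(C)C)c(OC)ccc3c2C(=O)OC)c(OCOC)c1
F8 | step 7 | {2-[2,4-bis(methoxymethoxy)phenyl]-6-methoxy-7-(3-methylbut-2-en-1-yl)-1-benzofuran-3-yl}methanol | COCOc1ccc(-c2oc3c(CC=C(C)C)c(OC)ccc3c2CO)c(OCOC)c1
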